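# Proposed synthesis of glycyrrhizaisoflavone C (19)

## The problem

Glycyrrhizaisoflavone C (19) is a 7-hydroxyisoflavone whose ring B (C1' bonded to C3 of the chromone) is pentasubstituted: methoxyl at C2', a 2,2-dimethyldihydropyran (ring D) fused across C3'–C4' with its oxygen on C4', hydrogen at C5' and a free hydroxyl at C6'. There is no stereocentre, so nothing can be relayed from one centre to another and the difficulty lies in connectivity and regiochemistry. Three things must be secured: the C3–C1' bond to an aryl group with oxygen on both ortho carbons, the fusion of ring D to C3' and not to C5', and the distinction between the C2' and C6' oxygens, which must end as a methyl ether and a free phenol. Several groups dislike rough treatment: hydroxide or amines open the γ-pyrone on heating and its C2=C3 bond can be over-reduced, the tertiary alkyl aryl ether of ring D (and any tertiary propargylic ether leading to it) ionises in strong acid, and the phloroglucinol-type ring B is easily oxidised or attacked by electrophiles. The exploitable feature is that ring D grows from the C4' oxygen, which lies on the axis through C1' and C4'. If C2' and C6' carry the same group, ring B has a mirror plane through that axis, C3' and C5' are equivalent, and an annulation launched from O4' has one possible product. The price is that the two flanking oxygens must be told apart after ring D exists, when the only difference is steric: O2' then lies between the ring D methylene and the chromone, O6' between the chromone and a hydrogen.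

## Retrosynthesis

**19 back to triol 16 (O–CH3 at C2' and two O–Si bonds).** The methyl group is placed last, on the only phenol left free in bis-silyl ether 17, which gives 18 and then 19. Carrying the methyl ether from the start would save three steps, but C3' and C5' would become different and the ring D annulation would lose its regiocontrol. Triol 16 has all three oxygens free. The forward steps ask that a bulky silyl chloride cap the ring A hydroxyl and the C6' hydroxyl (one ortho substituent) but not the C2' hydroxyl (two), that the flanked phenol of 17 still accept a methyl group, and that fluoride release 19 without opening the pyrone.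

**16 back to chromene 15 (two C–H bonds of ring D and three O–benzyl bonds).** One hydrogenation undoes both. This lets ring D be made at the chromene level, which is what a pericyclic annulation delivers, and lets all three phenols travel as benzyl ethers that tolerate base, heat and dilute acid. Compound 15 is symmetric in its ring B oxygens and needs no selective chemistry. The forward step must leave the C2=C3 bond of the chromone intact.

**15 back to propargyl ether 11 (C3'–C bond and O–CMe2 bond, ring D).** This is the key cut. Acid-mediated prenylation and cyclisation of a phenol would give C- and O-alkylation mixtures and expose the benzyl ethers to acid. A bimolecular cycloaddition would depend on trapping a transient quinone methide. The propargyl ether route is unimolecular and needs only heat. Precursor 11 lacks ring D and keeps the mirror plane of ring B. The forward reaction needs free ortho positions and an inert medium.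

**11 back to phenol 9 and chloride 10 (O4'–C bond).** A tertiary propargylic ether cannot be made by a plain substitution, so the forward step is a copper-catalysed O-propargylation. It is placed after the chromone is complete because the terminal alkyne and the tertiary ether would survive neither an oxidative rearrangement nor hot acid. Phenol 9 has a single free hydroxyl, so no selectivity is needed.

**9 back to chalcone 7 (C3–C1' and O1–C2 bonds of the chromone).** The pyrone is opened to dimethyl acetal 8, and a 1,2-shift of ring B is reversed. A cross-coupling at C3 would need an arylmetal with two ortho alkoxy groups. Such a reagent loses its metal easily, and preparing it from 1 raises a positional question with no carbonyl to answer it. In 7 the carbon that becomes C2 is already bonded to C1', so the position of ring B is fixed, and its electron-rich character makes it a good migrating group. The forward step asks for an oxidant that attacks the enone faster than the arene, and for an acid treatment that closes the ring and removes the 4'-O protecting group while sparing the benzyl ethers.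

**7 back to aldehyde 4 and ketone 6 (Cα=Cβ bond).** A crossed aldol condensation joins the two aromatic halves, each made in one or two steps. The aldehyde has no α-hydrogen and the ketone a single enolisable methyl, so only one condensation product is possible. The 4-oxygen of the aldehyde must be masked, because a para-phenoxide would deactivate the formyl group.

**4 back to 3 and 1; 6 back to 5 (O–CH2OMe, C1'–CHO and O–benzyl bonds).** Formylation of 1 para to its free hydroxyl gives 3 with both benzyl ethers ortho to the formyl group and the future O4' distinguished. An acetal protecting group then gives 4. Ketone 6 comes from 5 by benzylation of the hydroxyl that is not hydrogen-bonded to the carbonyl.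

## Roads not taken

Alternative 1: Ring B would be built from a pyrone, cutting the C5'–C6' bond of the arene. The fully substituted pyrone 4-methoxy-6-methyl-5-(3-methylbut-2-en-1-yl)-3-(prop-2-en-1-yl)-2H-pyran-2-one A2 is opened by an alkoxide at the lactone carbonyl to a (Z)-β-methoxy-δ-oxo enoate. The methyl ketone enolate then attacks the ester in a Claisen condensation and aromatises to 5-methoxy-6-(3-methylbut-2-en-1-yl)-4-(prop-2-en-1-yl)benzene-1,3-diol A1, an isomer of A2.
- Merits: every oxygen of ring B in A1 is different from the moment the ring exists, because the methoxyl is locked between the allyl group (future C1') and the prenyl group (future C3'). The prenyl group has one hydroxyl neighbour, so closure of ring D is unambiguous. Here this road is better than the chosen one, which spends three steps on telling O2' from O6'.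
- Weak points: A2 needs two different C-alkylations of a methoxypyrone, the second at the unreactive C5. In the opened chain the most acidic position is the C–H between enol ether and ketone, whose enolate only returns the pyrone, so the productive methyl enolate is the minor one. From A1 the whole chromone is still missing: the allyl group must be cut down to an arylacetic acid without touching the prenyl group, joined to ring A by a Friedel–Crafts acylation that the tertiary ether of ring D must survive, and closed with a one-carbon unit. That is at least six more steps.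
- Comparison: the chosen plan sets against the better oxygen differentiation of A1 a convergent, classical isoflavone assembly from commercial aromatics and an annulation with a single possible outcome.

Alternative 2: Ring B would be assembled by a Danheiser benzannulation onto a pre-formed ring D. Heating the cyclobutenone 3,3-dimethyl-2-oxabicyclo[4.2.0]oct-1(6)-en-7-one A4 with the ynol ether 1-methoxypent-4-en-1-yne A5 opens A4 to a vinylketene, which adds the alkyne in a [2+2] reaction. The adduct opens to a dienylketene that closes to the phenol 5-methoxy-2,2-dimethyl-6-(prop-2-en-1-yl)-3,4-dihydro-2H-chromen-7-ol A3, forming C6'–C1', C2'–C3' and C5'–C6'.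
- Merits: the mechanism fixes the regiochemistry, so in A3 the methoxyl appears next to ring D and the hydroxyl at C6' with no late differentiation. As in alternative 1, this is an advantage over the chosen plan.
- Weak points: neither partner is available. A4 is a strained vinylogous ester that would itself take several steps. A5 is a volatile, acid- and heat-sensitive alkoxyalkyne whose doubly activated methylene invites isomerisation to the allene at the reaction temperature. After A3 the same long conversion of the allyl group into the chromone remains, with an acid-sensitive ring D on board.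
- Comparison: the chosen plan has the isoflavone in place before any ring D chemistry begins and uses only purchasable building blocks. It pays with the three-step end game.

Alternative 3: Ring D would be closed by a [4+2] cycloaddition. Aminomethylation of phenol 9 would give the Mannich base 7-(benzyloxy)-3-{2,6-bis(benzyloxy)-3-[(dimethylamino)methyl]-4-hydroxyphenyl}-4H-chromen-4-one A7. On heating, A7 loses its amine, and the resulting ortho-quinone methide adds 2-methylprop-1-ene A8, forming the CH2–CH2 bond and the O–CMe2 bond and giving 7-(benzyloxy)-3-[5,7-bis(benzyloxy)-2,2-dimethyl-3,4-dihydro-2H-chromen-6-yl]-4H-chromen-4-one A6.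
- Merits: this road uses the same symmetric ring B, so its regiochemical certainty equals that of the chosen plan. It is equally long (aminomethylation to A7 and cycloaddition against etherification and rearrangement). In A6 the ring is already saturated, and neither a propargylic chloride nor copper is needed.
- Weak points: A8 is a gas and an unactivated alkene, whereas ortho-quinone methides prefer electron-rich partners. The trapping therefore needs pressure, a large excess and high temperature, during which the quinone methide from A7 can dimerise, take back the amine or add the phenol of another molecule. The Mannich step that leads to A7 can also aminomethylate both C3' and C5'.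
- Comparison: the saving of one alkene reduction on the way through A6 is worth nothing here, because hydrogenolysis of the benzyl ethers is needed anyway. The chosen plan is preferred on reliability, not on length: its ring closure is unimolecular and every intermediate is tethered.

Key step: step 7

Assumption: 3,5-bis(benzyloxy)phenol (1), the dibenzyl ether of phloroglucinol, is taken as a commercial starting material; its free hydroxyl becomes the C4' oxygen.

## Route

Step 1
Reactants: 1 3,5-bis(benzyloxy)phenol
Product: 3 2,6-bis(benzyloxy)-4-hydroxybenzaldehyde, via iminium chloride 2 (not isolated)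
Conditions: POCl3, DMF, MeCN, 0 °C to rt; then H2O, 50 °C
Reagents that add atoms: N,N-dimethylformamide CN(C)C=O; water O
Why: Vilsmeier–Haack formylation; with 3,5-dialkoxyphenols the chloroiminium ion attacks mainly para to the free hydroxyl, between the two ethers, and hydrolysis of iminium salt 2 releases the aldehyde. The ortho-formyl isomer is internally hydrogen-bonded, much less polar, and should be removed by chromatography.

Step 2
Reactants: 3 2,6-bis(benzyloxy)-4-hydroxybenzaldehyde
Product: 4 2,6-bis(benzyloxy)-4-(methoxymethoxy)benzaldehyde
Conditions: MOMCl, K2CO3, acetone, 0 °C to rt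
Reagents that add atoms: chloromethyl methyl ether COCCl
Why: Williamson-type O-alkylation of an acidic, unhindered phenol para to the formyl group. The acetal keeps the aldehyde electrophilic in the aldol step and is removed later by dilute acid that leaves benzyl ethers alone.

Step 3
Reactants: 5 1-(2,4-dihydroxyphenyl)ethan-1-one (2,4-dihydroxyacetophenone)
Product: 6 1-[4-(benzyloxy)-2-hydroxyphenyl]ethan-1-one
Conditions: BnBr (1.05 equiv), K2CO3, acetone, reflux
Reagents that add atoms: benzyl bromide BrCc1ccccc1
Why: Selective Williamson etherification; the 2-hydroxyl is held in a hydrogen bond to the ketone, so the weak base and one equivalent of halide should alkylate only the 4-hydroxyl.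

Step 4
Reactants: 4 2,6-bis(benzyloxy)-4-(methoxymethoxy)benzaldehyde; 6 1-[4-(benzyloxy)-2-hydroxyphenyl]ethan-1-one
Product: 7 (E)-1-[4-(benzyloxy)-2-hydroxyphenyl]-3-[2,6-bis(benzyloxy)-4-(methoxymethoxy)phenyl]prop-2-en-1-one
Conditions: KOH (aq), EtOH, rt
Reagents that add atoms: none
Why: Claisen–Schmidt condensation; the aldehyde has no α-hydrogen, the aldol adduct dehydrates to the (E)-enone under thermodynamic control, and the di-ortho-alkoxy aryl group disfavours closure to a flavanone. Acetal and benzyl ethers are stable to alkali.

Step 5
Reactants: 7 (E)-1-[4-(benzyloxy)-2-hydroxyphenyl]-3-[2,6-bis(benzyloxy)-4-(methoxymethoxy)phenyl]prop-2-en-1-one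
Product: 9 7-(benzyloxy)-3-[2,6-bis(benzyloxy)-4-hydroxyphenyl]-4H-chromen-4-one, via dimethyl acetal 8 (not isolated)
Conditions: Tl(NO3)3·3H2O, MeOH, rt; then 3 M HCl, MeOH, 60 °C
Reagents that add atoms: none
Why: Oxidative 1,2-aryl rearrangement of a 2'-hydroxychalcone by a trivalent thallium salt: methoxythallation of the enone, then migration of the electron-rich ring B from Cβ to Cα with loss of monovalent thallium gives acetal 8, whose two methoxy groups come from the solvent and leave again. Acid then closes the pyrone by attack of the phenol on the acetal carbon and loss of methanol, and removes the methoxymethyl group in the same operation.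

Step 6
Reactants: 9 7-(benzyloxy)-3-[2,6-bis(benzyloxy)-4-hydroxyphenyl]-4H-chromen-4-one; 10 3-chloro-3-methylbut-1-yne
Product: 11 7-(benzyloxy)-3-{2,6-bis(benzyloxy)-4-[(2-methylbut-3-yn-2-yl)oxy]phenyl}-4H-chromen-4-one
Conditions: CuCl2·2H2O (cat.), DBU, MeCN, 0 °C
Reagents that add atoms: none
Why: Copper-catalysed O-propargylation of a phenol with a tertiary propargylic chloride, which proceeds through a copper-bound propargyl/allenyl electrophile and avoids the elimination of a direct substitution. Compound 9 has one free hydroxyl flanked by two hydrogens, and the cold, non-nucleophilic base should leave the chromone closed.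

Step 7
Reactants: 11 7-(benzyloxy)-3-{2,6-bis(benzyloxy)-4-[(2-methylbut-3-yn-2-yl)oxy]phenyl}-4H-chromen-4-one
Product: 15 7-(benzyloxy)-3-[5,7-bis(benzyloxy)-2,2-dimethyl-2H-chromen-6-yl]-4H-chromen-4-one, via allenyl dienone 12 (not isolated), via ortho-allenylphenol 13 (not isolated), via ortho-quinone methide 14 (not isolated)
Conditions: o-xylene, 140 °C (sealed tube)
Reagents that add atoms: none
Why: Aromatic propargyl Claisen cascade, the established thermal conversion of aryl 1,1-dimethylpropargyl ethers into 2,2-dimethyl-2H-chromenes. A [3,3]-sigmatropic shift moves the propargyl unit from O4' to C3', forming the C3'–C bond and giving allenyl dienone 12, which enolises to ortho-allenylphenol 13. A 1,5-hydrogen shift from the phenolic O–H to the central allene carbon gives the (Z)-ortho-quinone methide 14, with the carbonyl oxygen and the dimethylvinyl terminus held cis. A thermal six-electron oxa-electrocyclisation then forms the O–CMe2 bond and closes ring D as a six-membered 2H-pyran, and the return of aromaticity to ring B drives the sequence. No stereocentre is created. The only selectivity needed is between C3' and C5'; because C2' and C6' both carry benzyloxy groups, the two ortho carbons are related by the mirror plane through C1' and C4' and either leads to 15. Both ortho carbons bear hydrogen, so 12 can tautomerise instead of migrating further, the geminal methyl groups speed the sigmatropic step and exclude benzofuran formation, and benzyl ethers and chromone are inert to heat in a neutral hydrocarbon.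

Step 8
Reactants: 15 7-(benzyloxy)-3-[5,7-bis(benzyloxy)-2,2-dimethyl-2H-chromen-6-yl]-4H-chromen-4-one
Product: 16 3-(5,7-dihydroxy-2,2-dimethyl-3,4-dihydro-2H-chromen-6-yl)-7-hydroxy-4H-chromen-4-one
Conditions: H2 (1 atm), 10% Pd/C, EtOAc–MeOH, rt
Reagents that add atoms: none
Why: Catalytic hydrogenation and hydrogenolysis: the cis-disubstituted styrene-type double bond of ring D is saturated and the three benzyl ethers are cleaved. The C2=C3 bond of the chromone is a vinylogous ester shielded by the di-ortho-substituted ring B and should survive if the reaction is stopped at completion.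

Step 9
Reactants: 16 3-(5,7-dihydroxy-2,2-dimethyl-3,4-dihydro-2H-chromen-6-yl)-7-hydroxy-4H-chromen-4-one
Product: 17 3-{5-hydroxy-2,2-dimethyl-7-[tri(propan-2-yl)silyloxy]-3,4-dihydro-2H-chromen-6-yl}-7-[tri(propan-2-yl)silyloxy]-4H-chromen-4-one
Conditions: TIPSCl (2.1 equiv), imidazole, DMF, 0 °C to rt
Reagents that add atoms: chlorotri(propan-2-yl)silane CC(C)[Si](Cl)(C(C)C)C(C)C
Why: Sterically controlled silylation: the ring A hydroxyl (most acidic, unhindered) and the ring B hydroxyl with a hydrogen neighbour should react with the bulky chloride, while the hydroxyl between the ring D methylene and the chromone should stay free. Wrongly silylated material can be returned to 16 with fluoride.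

Step 10
Reactants: 17 3-{5-hydroxy-2,2-dimethyl-7-[tri(propan-2-yl)silyloxy]-3,4-dihydro-2H-chromen-6-yl}-7-[tri(propan-2-yl)silyloxy]-4H-chromen-4-one
Product: 18 3-{5-methoxy-2,2-dimethyl-7-[tri(propan-2-yl)silyloxy]-3,4-dihydro-2H-chromen-6-yl}-7-[tri(propan-2-yl)silyloxy]-4H-chromen-4-one
Conditions: MeI, K2CO3, acetone, 40 °C
Reagents that add atoms: iodomethane CI
Why: Williamson methylation of the only free phenol; iodomethane is small enough to reach the flanked phenoxide, and aryl triisopropylsilyl ethers tolerate K2CO3 in dry acetone.

Step 11
Reactants: 18 3-{5-methoxy-2,2-dimethyl-7-[tri(propan-2-yl)silyloxy]-3,4-dihydro-2H-chromen-6-yl}-7-[tri(propan-2-yl)silyloxy]-4H-chromen-4-one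
Product: 19 7-hydroxy-3-(7-hydroxy-5-methoxy-2,2-dimethyl-3,4-dihydro-2H-chromen-6-yl)-4H-chromen-4-one (glycyrrhizaisoflavone C)
Conditions: TBAF, AcOH, THF, 0 °C
Reagents that add atoms: none
Why: Fluoride-induced cleavage of both aryl silyl ethers, driven by the Si–F bond. Acetic acid keeps the liberated phenoxides protonated so that the γ-pyrone is not opened; the methyl ether and ring D are untouched.

## Compound list

1 | 3,5-bis(benzyloxy)phenol | Oc1cc(OCc2ccccc2)cc(OCc2ccccc2)c1 | starting material
2 | N-{[2,6-bis(benzyloxy)-4-hydroxyphenyl]methylidene}-N-methylmethanaminium chloride | C[N+](C)=Cc1c(OCc2ccccc2)cc(O)cc1OCc1ccccc1.[Cl-] | intermediate (not isolated)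
3 | 2,6-bis(benzyloxy)-4-hydroxybenzaldehyde | O=Cc1c(OCc2ccccc2)cc(O)cc1OCc1ccccc1 | intermediate
4 | 2,6-bis(benzyloxy)-4-(methoxymethoxy)benzaldehyde | COCOc1cc(OCc2ccccc2)c(C=O)c(OCc2ccccc2)c1 | intermediate
5 | 1-(2,4-dihydroxyphenyl)ethan-1-one | CC(=O)c1ccc(O)cc1O | starting material
6 | 1-[4-(benzyloxy)-2-hydroxyphenyl]ethan-1-one | CC(=O)c1ccc(OCc2ccccc2)cc1O | intermediate
7 | (E)-1-[4-(benzyloxy)-2-hydroxyphenyl]-3-[2,6-bis(benzyloxy)-4-(methoxymethoxy)phenyl]prop-2-en-1-one | COCOc1cc(OCc2ccccc2)c(/C=C/C(=O)c2ccc(OCc3ccccc3)cc2O)c(OCc2ccccc2)c1 | intermediate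
8 | 1-[4-(benzyloxy)-2-hydroxyphenyl]-2-[2,6-bis(benzyloxy)-4-(methoxymethoxy)phenyl]-3,3-dimethoxypropan-1-one (racemic) | COCOc1cc(OCc2ccccc2)c(C(C(OC)OC)C(=O)c2ccc(OCc3ccccc3)cc2O)c(OCc2ccccc2)c1 | intermediate (not isolated)
9 | 7-(benzyloxy)-3-[2,6-bis(benzyloxy)-4-hydroxyphenyl]-4H-chromen-4-one | Oc1cc(OCc2ccccc2)c(-c2coc3cc(OCc4ccccc4)ccc3c2=O)c(OCc2ccccc2)c1 | intermediate
10 | 3-chloro-3-methylbut-1-yne | C#CC(C)(C)Cl | starting material
11 | 7-(benzyloxy)-3-{2,6-bis(benzyloxy)-4-[(2-methylbut-3-yn-2-yl)oxy]phenyl}-4H-chromen-4-one | C#CC(C)(C)Oc1cc(OCc2ccccc2)c(-c2coc3cc(OCc4ccccc4)ccc3c2=O)c(OCc2ccccc2)c1 | intermediate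
12 | 7-(benzyloxy)-3-[2,6-bis(benzyloxy)-3-(3-methylbuta-1,2-dien-1-yl)-4-oxocyclohexa-1,5-dien-1-yl]-4H-chromen-4-one (racemic) | CC(C)=C=CC1C(=O)C=C(OCc2ccccc2)C(-c2coc3cc(OCc4ccccc4)ccc3c2=O)=C1OCc1ccccc1 | intermediate (not isolated)
13 | 7-(benzyloxy)-3-[2,6-bis(benzyloxy)-4-hydroxy-3-(3-methylbuta-1,2-dien-1-yl)phenyl]-4H-chromen-4-one | CC(C)=C=Cc1c(O)cc(OCc2ccccc2)c(-c2coc3cc(OCc4ccccc4)ccc3c2=O)c1OCc1ccccc1 | intermediate (not isolated)
14 | 7-(benzyloxy)-3-[(3Z)-2,6-bis(benzyloxy)-3-(3-methylbut-2-en-1-ylidene)-4-oxocyclohexa-1,5-dien-1-yl]-4H-chromen-4-one | CC(C)=C/C=C1\C(=O)C=C(OCc2ccccc2)C(-c2coc3cc(OCc4ccccc4)ccc3c2=O)=C1OCc1ccccc1 | intermediate (not isolated)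
15 | 7-(benzyloxy)-3-[5,7-bis(benzyloxy)-2,2-dimethyl-2H-chromen-6-yl]-4H-chromen-4-one | CC1(C)C=Cc2c(cc(OCc3ccccc3)c(-c3coc4cc(OCc5ccccc5)ccc4c3=O)c2OCc2ccccc2)O1 | intermediate
16 | 3-(5,7-dihydroxy-2,2-dimethyl-3,4-dihydro-2H-chromen-6-yl)-7-hydroxy-4H-chromen-4-one | CC1(C)CCc2c(cc(O)c(-c3coc4cc(O)ccc4c3=O)c2O)O1 | intermediate
17 | 3-{5-hydroxy-2,2-dimethyl-7-[tri(propan-2-yl)silyloxy]-3,4-dihydro-2H-chromen-6-yl}-7-[tri(propan-2-yl)silyloxy]-4H-chromen-4-one | CC1(C)CCc2c(cc(O[Si](C(C)C)(C(C)C)C(C)C)c(-c3coc4cc(O[Si](C(C)C)(C(C)C)C(C)C)ccc4c3=O)c2O)O1 | intermediate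
18 | 3-{5-methoxy-2,2-dimethyl-7-[tri(propan-2-yl)silyloxy]-3,4-dihydro-2H-chromen-6-yl}-7-[tri(propan-2-yl)silyloxy]-4H-chromen-4-one | COc1c2c(cc(O[Si](C(C)C)(C(C)C)C(C)C)c1-c1coc3cc(O[Si](C(C)C)(C(C)C)C(C)C)ccc3c1=O)OC(C)(C)CC2 | intermediate
19 | 7-hydroxy-3-(7-hydroxy-5-methoxy-2,2-dimethyl-3,4-dihydro-2H-chromen-6-yl)-4H-chromen-4-one (glycyrrhizaisoflavone C) | COc1c2c(cc(O)c1-c1coc3cc(O)ccc3c1=O)OC(C)(C)CC2 | target

## Step count and least certain steps

Total: 11 steps. Longest linear sequence: 10 steps (from 1 through steps 1, 2, 4, 5, 6, 7, 8, 9, 10 and 11); step 3 is a one-step side branch.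

**Step 7 (key step).** The likeliest failures are thermal loss of the tertiary propargylic side chain by elimination, which would return phenol 9, and oligomerisation of the quinone methide before it closes. The fallback sets out from 9 and builds ring D by a formal [3+3] condensation instead of a sigmatropic shift: 9 is heated with 3-methylbut-2-enal and catalytic ethylenediammonium diacetate in toluene. C-alkylation at C3' (either ortho carbon, by the same symmetry) and dehydration give the same quinone methide 14, which closes to 15. The route is rejoined at 15 and no new compound is made (F0).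

**Step 9.** The likeliest failure is insufficient discrimination between the two ring B hydroxyls, so that silylation either spreads to the flanked hydroxyl or stops short of the less hindered one. The fallback moves the discrimination from a protection to a deprotection and sets out from 15. Hydrogenation over Pd/C in the presence of pyridine, which suppresses benzyl ether hydrogenolysis, should saturate only the ring D double bond and give 7-(benzyloxy)-3-[5,7-bis(benzyloxy)-2,2-dimethyl-3,4-dihydro-2H-chromen-6-yl]-4H-chromen-4-one F1 (the same structure as A6). BCl3 in CH2Cl2 at −78 °C cleaves preferentially an aryl ether forced out of conjugation by two ortho substituents, and should give 7-(benzyloxy)-3-[7-(benzyloxy)-5-hydroxy-2,2-dimethyl-3,4-dihydro-2H-chromen-6-yl]-4H-chromen-4-one F2. Methylation with MeI and K2CO3 then gives 7-(benzyloxy)-3-[7-(benzyloxy)-5-methoxy-2,2-dimethyl-3,4-dihydro-2H-chromen-6-yl]-4H-chromen-4-one F3. Hydrogenolysis over Pd/C removes the two remaining benzyl groups, and the route is rejoined at 19.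

**Step 5.** The likeliest failures are oxidative attack of the thallium salt on the electron-rich ring B (ring metalation or nitration), aurone-type closure by the free 2-hydroxyl competing with the aryl shift, and partial loss of benzyl groups in the hot acid. The fallback sets out from 7 and replaces the electrophilic oxidant by a nucleophilic one. The 2-hydroxyl is protected with MOMCl and NaH to give (E)-1-[4-(benzyloxy)-2-(methoxymethoxy)phenyl]-3-[2,6-bis(benzyloxy)-4-(methoxymethoxy)phenyl]prop-2-en-1-one F4. Weitz–Scheffer epoxidation with H2O2 and NaOH gives the racemic trans epoxide [4-(benzyloxy)-2-(methoxymethoxy)phenyl]{3-[2,6-bis(benzyloxy)-4-(methoxymethoxy)phenyl]oxiran-2-yl}methanone F5. BF3·OEt2 opens the epoxide at the benzylic carbon and induces a 1,2-shift of the aroyl group, giving 3-[4-(benzyloxy)-2-(methoxymethoxy)phenyl]-2-[2,6-bis(benzyloxy)-4-(methoxymethoxy)phenyl]-3-oxopropanal F6. HCl in methanol removes both acetal groups and cyclodehydrates, and the route is rejoined at 9.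

**Step 1.** The likeliest failure is poor positional selectivity: formylation ortho to the free hydroxyl, or twofold formylation. The fallback sets out from 1 and uses steric blocking in place of the innate para preference. Silylation with TIPSCl and imidazole gives [3,5-bis(benzyloxy)phenoxy]tri(propan-2-yl)silane F7. Vilsmeier–Haack formylation is then steered away from both positions next to the bulky silyloxy group and should give 2,6-bis(benzyloxy)-4-{[tri(propan-2-yl)silyl]oxy}benzaldehyde F8. TBAF removes the silyl group, and the route is rejoined at 3.

## Further compounds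

F0 | step 7 | none | none
F1 | step 9 | 7-(benzyloxy)-3-[5,7-bis(benzyloxy)-2,2-dimethyl-3,4-dihydro-2H-chromen-6-yl]-4H-chromen-4-one | CC1(C)CCc2c(cc(OCc3ccccc3)c(-c3coc4cc(OCc5ccccc5)ccc4c3=O)c2OCc2ccccc2)O1
F2 | step 9 | 7-(benzyloxy)-3-[7-(benzyloxy)-5-hydroxy-2,2-dimethyl-3,4-dihydro-2H-chromen-6-yl]-4H-chromen-4-one | CC1(C)CCc2c(cc(OCc3ccccc3)c(-c3coc4cc(OCc5ccccc5)ccc4c3=O)c2O)O1
F3 | step 9 | 7-(benzyloxy)-3-[7-(benzyloxy)-5-methoxy-2,2-dimethyl-3,4-dihydro-2H-chromen-6-yl]-4H-chromen-4-one | COc1c2c(cc(OCc3ccccc3)c1-c1coc3cc(OCc4ccccc4)ccc3c1=O)OC(C)(C)CC2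
F4 | step 5 | (E)-1-[4-(benzyloxy)-2-(methoxymethoxy)phenyl]-3-[2,6-bis(benzyloxy)-4-(methoxymethoxy)phenyl]prop-2-en-1-one | COCOc1cc(OCc2ccccc2)c(/C=C/C(=O)c2ccc(OCc3ccccc3)cc2OCOC)c(OCc2ccccc2)c1
F5 | step 5 | [4-(benzyloxy)-2-(methoxymethoxy)phenyl]{3-[2,6-bis(benzyloxy)-4-(methoxymethoxy)phenyl]oxiran-2-yl}methanone (trans, racemic; one enantiomer drawn) | COCOc1cc(OCc2ccccc2)c([C@H]2O[C@@H]2C(=O)c2ccc(OCc3ccccc3)cc2OCOC)c(OCc2ccccc2)c1
F6 | step 5 | 3-[4-(benzyloxy)-2-(methoxymethoxy)phenyl]-2-[2,6-bis(benzyloxy)-4-(methoxymethoxy)phenyl]-3-oxopropanal (racemic) | COCOc1cc(OCc2ccccc2)c(C(C=O)C(=O)c2ccc(OCc3ccccc3)cc2OCOC)c(OCc2ccccc2)c1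
F7 | step 1 | [3,5-bis(benzyloxy)phenoxy]tri(propan-2-yl)silane | CC(C)[Si](Oc1cc(OCc2ccccc2)cc(OCc2ccccc2)c1)(C(C)C)C(C)C
F8 | step 1 | 2,6-bis(benzyloxy)-4-{[tri(propan-2-yl)silyl]oxy}benzaldehyde | CC(C)[Si](Oc1cc(OCc2ccccc2)c(C=O)c(OCc2ccccc2)c1)(C(C)C)C(C)C
A1 | alternative 1 | 5-methoxy-6-(3-methylbut-2-en-1-yl)-4-(prop-2-en-1-yl)benzene-1,3-diol | C=CCc1c(O)cc(O)c(CC=C(C)C)c1OC
A2 | alternative 1 | 4-methoxy-6-methyl-5-(3-methylbut-2-en-1-yl)-3-(prop-2-en-1-yl)-2H-pyran-2-one | C=CCC1=C(OC)C(CC=C(C)C)=C(C)OC1=O
A3 | alternative 2 | 5-methoxy-2,2-dimethyl-6-(prop-2-en-1-yl)-3,4-dihydro-2H-chromen-7-ol | C=CCc1c(O)cc2OC(C)(C)CCc2c1OC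
A4 | alternative 2 | 3,3-dimethyl-2-oxabicyclo[4.2.0]oct-1(6)-en-7-one | CC1(C)CCC2=C(O1)CC2=O
A5 | alternative 2 | 1-methoxypent-4-en-1-yne | COC#CCC=C
A6 | alternative 3 | 7-(benzyloxy)-3-[5,7-bis(benzyloxy)-2,2-dimethyl-3,4-dihydro-2H-chromen-6-yl]-4H-chromen-4-one | CC1(C)CCc2c(cc(OCc3ccccc3)c(-c3coc4cc(OCc5ccccc5)ccc4c3=O)c2OCc2ccccc2)O1
A7 | alternative 3 | 7-(benzyloxy)-3-{2,6-bis(benzyloxy)-3-[(dimethylamino)methyl]-4-hydroxyphenyl}-4H-chromen-4-one | CN(C)Cc1c(O)cc(OCc2ccccc2)c(-c2coc3cc(OCc4ccccc4)ccc3c2=O)c1OCc1ccccc1
A8 | alternative 3 | 2-methylprop-1-ene | CC(C)=C
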